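**Retrosynthetic overview**
- The flavanone pyranone ring is closed last on the para oxygen of the phloroglucinol-type aryl ring (chromone, then asymmetric conjugate addition of phenyl); the 5-OH is freed by chelation-controlled demethylation.
- The strategy rests on the benzene ring of the flavan unit, C4a''–C5''–C6''–C7''–C8''–C8a'' (double primes = flavan unit). Its para oxygens at C5'' and C8'', the differentiated oxygen at C7'' and the pyran oxygen on C8a'' are the pattern of a Dötz benzannulation, which forms C5''–C6'', C7''–C8'' and C8''–C8a'' from a dihydropyranyl methoxycarbene chromium complex, an ethynylboronate and CO.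
- The carbene sits on C5 of a trans-4-aryl-2-phenyl-3,4-dihydro-2H-pyran that already carries both flavan stereocentres; it comes from a δ-lactone made by chalcone formation, asymmetric malonate addition (C4'') and asymmetric ketone reduction (C2'').
- Ring order: flavan pyran ring (as the lactone), flavan benzene ring (key step), flavanone pyranone ring.

Key step: step 10

Remark: the target carries no atropisomer descriptor, so rotation about the C4''–C6 bond is taken as free and the two ortho positions of the phloroglucinol-type ring count as equivalent until step 15.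

**Step 1**
Reactants: 1 4-hydroxy-2,6-dimethoxybenzaldehyde
Product: 2 4-(benzyloxy)-2,6-dimethoxybenzaldehyde
Conditions: BnBr, K2CO3, DMF, rt
Reagents that add atoms: benzyl bromide, BrCc1ccccc1
Why: Williamson etherification of the only acidic OH; the benzyl ether masks the oxygen that becomes O1 of the flavanone and should survive every step up to the hydrogenolysis in step 14.

**Step 2**
Reactants: 2 4-(benzyloxy)-2,6-dimethoxybenzaldehyde; 3 acetophenone
Product: 4 (E)-3-[4-(benzyloxy)-2,6-dimethoxyphenyl]-1-phenylprop-2-en-1-one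
Conditions: KOH, EtOH/H2O, rt
Reagents that add atoms: none
Why: Claisen–Schmidt condensation of a non-enolisable aldehyde with the acetophenone enolate; dehydration gives the conjugated (E)-enone.

**Step 3**
Reactants: 4 (E)-chalcone; 5 dimethyl malonate
Product: 6 dimethyl 2-[(1R)-1-[4-(benzyloxy)-2,6-dimethoxyphenyl]-3-oxo-3-phenylpropyl]propanedioate
Conditions: 9-amino-9-deoxy-epi-quinidine N'-[3,5-bis(trifluoromethyl)phenyl]thiourea (10 mol %), toluene, rt → 40 °C
Reagents that add atoms: none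
Why: Bifunctional thiourea/tertiary-amine catalysed asymmetric Michael addition of a malonate to a chalcone, in which the thiourea binds the enone carbonyl and the quinuclidine delivers the malonate to one β-face, setting the aryl-bearing centre (future C4'') as (R); the quinidine-derived catalyst is taken for this sense, its quinine-derived pseudoenantiomer is the alternative, and the outcome is read later at the lactone stage as trans against cis.

**Step 4**
Reactants: 6 keto diester
Product: 7 methyl (3R)-3-[4-(benzyloxy)-2,6-dimethoxyphenyl]-5-oxo-5-phenylpentanoate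
Conditions: LiCl, H2O, DMSO, 150 °C
Reagents that add atoms: none
Why: Krapcho dealkoxycarbonylation (chloride demethylates one ester of the geminal diester and the carboxylate loses CO2); the stereocentre is β to both carbonyl groups and is not touched.

**Step 5**
Reactants: 7 keto ester
Product: 9 (4R,6S)-4-[4-(benzyloxy)-2,6-dimethoxyphenyl]-6-phenyloxan-2-one (trans lactone), via hydroxy ester 8 (not isolated)
Conditions: RuCl[(S,S)-TsDPEN](p-cymene) (1 mol %), HCO2H/Et3N (5:2), DMF, 40 °C; then PPTS (10 mol %), toluene, 80 °C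
Reagents that add atoms: none
Why: Asymmetric transfer hydrogenation of an aryl alkyl ketone, where the (S,S)-TsDPEN ruthenium catalyst should give the (S)-benzylic alcohol (future C2'') under catalyst control as it does with acetophenone, followed by acid-catalysed lactonisation of the δ-hydroxy ester to the 4,6-trans δ-lactone.

**Step 6**
Reactants: 9 trans lactone
Product: 11 (4S,6S)-3-bromo-4-[4-(benzyloxy)-2,6-dimethoxyphenyl]-6-phenyloxan-2-one (C3 epimers), via lithium enolate 10 (not isolated)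
Conditions: LiN(i-Pr)2, THF, −78 °C; BrCCl2CCl2Br, −78 °C
Reagents that add atoms: 1,2-dibromotetrachloroethane, BrC(Cl)(Cl)C(Cl)(Cl)Br
Why: Electrophilic α-bromination of a lactone lithium enolate, chosen so that bromine is placed on the future C5 of the pyran without exposing the electron-rich trialkoxyphenyl ring to Br2; the configuration at C3 is irrelevant because this carbon becomes sp2.

**Step 7**
Reactants: 11 α-bromo lactone
Product: 12 (4S,6S)-3-bromo-4-[4-(benzyloxy)-2,6-dimethoxyphenyl]-6-phenyloxan-2-ol (mixture at C2 and C3)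
Conditions: i-Bu2AlH (1.1 equiv), CH2Cl2, −78 °C; aq KNaC4H4O6 work-up
Reagents that add atoms: none
Why: Partial reduction of a lactone to the lactol with one hydride equivalent; the tetrahedral aluminium alkoxide is stable at −78 °C, so over-reduction is avoided.

**Step 8**
Reactants: 12 bromo lactol
Product: 14 (2S,4S)-4-[4-(benzyloxy)-2,6-dimethoxyphenyl]-5-bromo-2-phenyl-3,4-dihydro-2H-pyran, via anomeric mesylate 13 (not isolated)
Conditions: MsCl, Et3N (excess), CH2Cl2, 0 °C → reflux
Reagents that add atoms: none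
Why: Activation of the anomeric hydroxyl as its mesylate and base-induced 1,2-elimination of the C–H next to bromine give the 5-bromo enol ether, the same elimination by which 2-haloglycals and 5-bromo-3,4-dihydro-2H-pyran are made from 2,3-dihalotetrahydropyrans.

**Step 9**
Reactants: 14 bromo dihydropyran; 15 chromium hexacarbonyl
Product: 18 pentacarbonyl{[(2S,4S)-4-[4-(benzyloxy)-2,6-dimethoxyphenyl]-2-phenyl-3,4-dihydro-2H-pyran-5-yl](methoxy)methylidene}chromium, via vinyllithium 16 (not isolated), via lithium acyl chromate 17 (not isolated)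
Conditions: t-BuLi (2.05 equiv), THF, −78 °C; Cr(CO)6, THF, −78 → 0 °C; evaporate; Me3OBF4, CH2Cl2/H2O, 0 °C
Reagents that add atoms: trimethyloxonium tetrafluoroborate, C[O+](C)C.F[B-](F)(F)F
Why: Fischer carbene synthesis (bromine–lithium exchange, addition of the alkenyllithium to a CO ligand, O-methylation of the acyl chromate with a hard oxonium salt); the lithio enol ether is kept at −78 °C and used at once because lithium and the ring oxygen are anti across the double bond.

**Step 10**
Reactants: 18 dihydropyranyl methoxycarbene chromium complex; 19 2-ethynyl-4,4,5,5-tetramethyl-1,3,2-dioxaborolane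
Product: 21 (2S,4S)-4-[4-(benzyloxy)-2,6-dimethoxyphenyl]-5-methoxy-2-phenyl-7-(4,4,5,5-tetramethyl-1,3,2-dioxaborolan-2-yl)chroman-8-ol, via arene chromium tricarbonyl complex 20 (not isolated)
Conditions: 19 (2 equiv), THF, 50 °C, argon; then air, Et2O, rt
Reagents that add atoms: none
Why: Thermal loss of one CO from the zerovalent chromium complex 18 lets alkyne 19 coordinate and insert into the Cr=C bond, giving a vinylcarbene whose new carbene carbon (future C7'') carries boron, and CO insertion then gives a chromium-bound dienylketene whose ketene carbon is the future C8''. This is the Dötz benzannulation of an alkenyl Fischer carbene complex, a reaction type known for simple terminal alkynes and for alkynylboronates. The one ring formed, the flavan benzene ring, closes by six-electron electrocyclisation between the ketene carbon and the enol ether carbon C6 of the dihydropyran (future C8a''), and tautomerisation of the cyclohexadienone gives the C8'' phenol, first as its Cr(CO)3 complex 20, which air releases. No stereocentre is created, and C2 and C4 of the pyran are sp3 carbons outside the reacting π system, so the trans relationship from steps 3 and 5 should be carried through unchanged. The step needs the alkyne to insert with its unsubstituted carbon bonding to the carbene carbon; for a terminal alkyne this is the sterically governed orientation, and the bulky pinacol boronate reinforces it, so that boron arrives at C7'', the hydroxyl at C8'' and the carbene methoxy group at C5''. Phenol formation should be favoured over cyclobutenone or five-membered-ring products because the complex is an alkenyl methoxycarbene and the reaction is run in THF at moderate temperature.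

**Step 11**
Reactants: 21 hydroxy boronate
Product: 22 2-[(2S,4S)-4-[4-(benzyloxy)-2,6-dimethoxyphenyl]-5,8-dimethoxy-2-phenylchroman-7-yl]-4,4,5,5-tetramethyl-1,3,2-dioxaborolane
Conditions: MeI, K2CO3, DMF, rt
Reagents that add atoms: methyl iodide, CI
Why: Williamson methylation of the one free phenol fixes the CO-derived oxygen as the C8'' methoxy group while boron still masks the C7'' oxygen.

**Step 12**
Reactants: 22 aryl boronate
Product: 23 (2S,4S)-4-[4-(benzyloxy)-2,6-dimethoxyphenyl]-5,8-dimethoxy-2-phenylchroman-7-ol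
Conditions: H2O2 (30 % aq), NaHCO3, THF/H2O, 0 °C → rt
Reagents that add atoms: hydrogen peroxide, OO
Why: Oxidation of an arylboronic ester by hydroperoxide (1,2-aryl shift from boron to oxygen, then hydrolysis) unveils the C7'' hydroxyl at the carbon that carried boron.

**Step 13**
Reactants: 23 C7'' phenol
Product: 24 {[(2S,4S)-4-[4-(benzyloxy)-2,6-dimethoxyphenyl]-5,8-dimethoxy-2-phenylchroman-7-yl]oxy}tri(propan-2-yl)silane
Conditions: i-Pr3SiCl, imidazole, DMF, rt
Reagents that add atoms: triisopropylsilyl chloride, CC(C)[Si](Cl)(C(C)C)C(C)C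
Why: Silylation of a phenol; the bulky silyl ether keeps the C7'' oxygen from directing any reaction to C6'' in steps 15–20 and is stable to hydrogenolysis, Grignard reagent and mild acid.

**Step 14**
Reactants: 24 benzyl ether
Product: 25 4-[(2S,4S)-5,8-dimethoxy-2-phenyl-7-(triisopropylsilyloxy)chroman-4-yl]-3,5-dimethoxyphenol
Conditions: H2 (1 atm), 10 % Pd/C, EtOAc, rt
Reagents that add atoms: none
Why: Catalytic hydrogenolysis of an aryl benzyl ether, which is much faster than cleavage of the secondary benzylic bonds of the flavan ring, frees the one phenol that becomes O1 of the flavanone.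

**Step 15**
Reactants: 25 phenol
Product: 27 6-hydroxy-2,4-dimethoxy-3-[(2S,4S)-5,8-dimethoxy-2-phenyl-7-(triisopropylsilyloxy)chroman-4-yl]benzaldehyde, via hydroxymethyl phenol 26 (not isolated)
Conditions: MgCl2, Et3N, (CH2O)n, MeCN, reflux
Reagents that add atoms: paraformaldehyde (formaldehyde), C=O
Why: Magnesium phenoxide-directed ortho-formylation (ortho-hydroxymethylation inside the magnesium chelate, then hydride transfer to a second formaldehyde) is specific for the position next to a free phenol and avoids the strong acids that could cleave the acid-labile C4''–aryl bond; the two ortho positions are equivalent.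

**Step 16**
Reactants: 27 salicylaldehyde
Product: 28 2-(1-hydroxyethyl)-3,5-dimethoxy-4-[(2S,4S)-5,8-dimethoxy-2-phenyl-7-(triisopropylsilyloxy)chroman-4-yl]phenol (carbinol epimers)
Conditions: MeMgBr (3 equiv), THF, −78 → 0 °C; aq NH4Cl
Reagents that add atoms: methylmagnesium bromide, C[Mg]Br
Why: Grignard addition to the aldehyde after deprotonation of the phenol; the new carbinol centre is oxidised away in step 17, so its configuration does not matter.

**Step 17**
Reactants: 28 benzylic alcohol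
Product: 29 1-[6-hydroxy-2,4-dimethoxy-3-[(2S,4S)-5,8-dimethoxy-2-phenyl-7-(triisopropylsilyloxy)chroman-4-yl]phenyl]ethan-1-one
Conditions: MnO2 (activated, excess), CH2Cl2, rt
Reagents that add atoms: none
Why: MnO2 oxidises the electron-rich benzylic alcohol to the ortho-hydroxyacetophenone selectively under neutral conditions.

**Step 18**
Reactants: 29 ortho-hydroxyacetophenone
Product: 31 6-[(2S,4S)-5,8-dimethoxy-2-phenyl-7-(triisopropylsilyloxy)chroman-4-yl]-5,7-dimethoxy-4H-chromen-4-one, via enaminone 30 (not isolated)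
Conditions: Me2NCH(OMe)2, toluene, 100 °C; then AcOH, 60 °C
Reagents that add atoms: N,N-dimethylformamide dimethyl acetal, COC(OC)N(C)C
Why: Enaminone chromone synthesis (condensation of the methyl ketone with the amide acetal, then acid-promoted addition–elimination by the ortho phenol with loss of dimethylamine) closes the pyranone ring on the former para oxygen, so the flavan unit ends on C6.

**Step 19**
Reactants: 31 chromone; 32 phenylboronic acid
Product: 33 (2R)-6-[(2S,4S)-5,8-dimethoxy-2-phenyl-7-(triisopropylsilyloxy)chroman-4-yl]-5,7-dimethoxy-2-phenylchroman-4-one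
Conditions: Pd(OCOCF3)2 (10 mol %), (S)-4-tert-butyl-2-(pyridin-2-yl)-4,5-dihydrooxazole (12 mol %), NH4PF6 (30 mol %), H2O (5 equiv), ClCH2CH2Cl, 60 °C
Reagents that add atoms: none
Why: Palladium-catalysed asymmetric conjugate addition of an arylboronic acid to a chromone, in which the cationic divalent palladium aryl complex of the pyridine–oxazoline ligand inserts the C2=C3 bond on one face and protonolysis of the palladium enolate gives the flavanone; the ligand sets the new C2 centre as (R) independently of the remote flavan centres, the (S)-ligand being chosen by analogy with its sense on cyclic enones and the (R)-ligand being the alternative.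

**Step 20**
Reactants: 33 5,7-dimethoxyflavanone
Product: 34 (2R)-6-[(2S,4S)-5,8-dimethoxy-2-phenyl-7-(triisopropylsilyloxy)chroman-4-yl]-5-hydroxy-7-methoxy-2-phenylchroman-4-one
Conditions: BCl3 (2 equiv), CH2Cl2, −78 → −30 °C; aq NaHCO3
Reagents that add atoms: none
Why: Chelation-controlled demethylation, in which BCl3 bound between the C4 carbonyl and the peri 5-methoxy oxygen activates only that methyl group for attack by chloride (the known selectivity for 5-methoxy groups of polymethoxylated flavonoids), so the 7-, 5''- and 8''-methoxy groups should stay.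

**Step 21**
Reactants: 34 silyl ether
Product: 35 (2R)-5-hydroxy-6-[(2S,4S)-7-hydroxy-5,8-dimethoxy-2-phenylchroman-4-yl]-7-methoxy-2-phenylchroman-4-one (target)
Conditions: Bu4NF, AcOH (1:1), THF, 0 °C
Reagents that add atoms: none
Why: Fluoride cleavage of an aryl silyl ether, buffered with acetic acid so that the base-sensitive 5-hydroxyflavanone is neither opened to the chalcone nor epimerised at C2.

**Compound list**
1 | 4-hydroxy-2,6-dimethoxybenzaldehyde | COc1cc(O)cc(OC)c1C=O | starting material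
2 | 4-(benzyloxy)-2,6-dimethoxybenzaldehyde | COc1cc(OCc2ccccc2)cc(OC)c1C=O | intermediate
3 | acetophenone | CC(=O)c1ccccc1 | starting material
4 | (E)-3-[4-(benzyloxy)-2,6-dimethoxyphenyl]-1-phenylprop-2-en-1-one | COc1cc(OCc2ccccc2)cc(OC)c1/C=C/C(=O)c1ccccc1 | intermediate
5 | dimethyl malonate | COC(=O)CC(=O)OC | starting material
6 | dimethyl 2-[(1R)-1-[4-(benzyloxy)-2,6-dimethoxyphenyl]-3-oxo-3-phenylpropyl]propanedioate | COc1cc(OCc2ccccc2)cc(OC)c1[C@H](CC(=O)c1ccccc1)C(C(=O)OC)C(=O)OC | intermediate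
7 | methyl (3R)-3-[4-(benzyloxy)-2,6-dimethoxyphenyl]-5-oxo-5-phenylpentanoate | COc1cc(OCc2ccccc2)cc(OC)c1[C@H](CC(=O)c1ccccc1)CC(=O)OC | intermediate
8 | methyl (3R,5S)-3-[4-(benzyloxy)-2,6-dimethoxyphenyl]-5-hydroxy-5-phenylpentanoate | COc1cc(OCc2ccccc2)cc(OC)c1[C@H](C[C@H](O)c1ccccc1)CC(=O)OC | intermediate
9 | (4R,6S)-4-[4-(benzyloxy)-2,6-dimethoxyphenyl]-6-phenyloxan-2-one (trans) | COc1cc(OCc2ccccc2)cc(OC)c1[C@@H]1C[C@@H](c2ccccc2)OC(=O)C1 | intermediate
10 | lithium (2S,4R)-4-[4-(benzyloxy)-2,6-dimethoxyphenyl]-2-phenyl-3,4-dihydro-2H-pyran-6-olate (lactone enolate) | COc1cc(OCc2ccccc2)cc(OC)c1[C@@H]1C[C@@H](c2ccccc2)OC(O[Li])=C1 | intermediate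
11 | (4S,6S)-3-bromo-4-[4-(benzyloxy)-2,6-dimethoxyphenyl]-6-phenyloxan-2-one (C3 epimers) | COc1cc(OCc2ccccc2)cc(OC)c1[C@@H]1C[C@@H](c2ccccc2)OC(=O)C1Br | intermediate
12 | (4S,6S)-3-bromo-4-[4-(benzyloxy)-2,6-dimethoxyphenyl]-6-phenyloxan-2-ol (mixture at C2, C3) | COc1cc(OCc2ccccc2)cc(OC)c1[C@@H]1C[C@@H](c2ccccc2)OC(O)C1Br | intermediate
13 | (4S,6S)-3-bromo-4-[4-(benzyloxy)-2,6-dimethoxyphenyl]-6-phenyloxan-2-yl methanesulfonate | COc1cc(OCc2ccccc2)cc(OC)c1[C@@H]1C[C@@H](c2ccccc2)OC(OS(C)(=O)=O)C1Br | intermediate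
14 | (2S,4S)-4-[4-(benzyloxy)-2,6-dimethoxyphenyl]-5-bromo-2-phenyl-3,4-dihydro-2H-pyran | COc1cc(OCc2ccccc2)cc(OC)c1[C@@H]1C[C@@H](c2ccccc2)OC=C1Br | intermediate
15 | chromium hexacarbonyl | O=C=[Cr](=C=O)(=C=O)(=C=O)(=C=O)=C=O | starting material
16 | [(2S,4R)-4-[4-(benzyloxy)-2,6-dimethoxyphenyl]-2-phenyl-3,4-dihydro-2H-pyran-5-yl]lithium | COc1cc(OCc2ccccc2)cc(OC)c1[C@@H]1C[C@@H](c2ccccc2)OC=C1[Li] | intermediate
17 | lithium pentacarbonyl[(2S,4S)-4-aryl-2-phenyl-3,4-dihydro-2H-pyran-5-carbonyl]chromate (aryl = 4-benzyloxy-2,6-dimethoxyphenyl) | COc1cc(OCc2ccccc2)cc(OC)c1[C@@H]1C[C@@H](c2ccccc2)OC=C1C([O-])=[Cr](=C=O)(=C=O)(=C=O)(=C=O)=C=O.[Li+] | intermediate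
18 | pentacarbonyl{[(2S,4S)-4-[4-(benzyloxy)-2,6-dimethoxyphenyl]-2-phenyl-3,4-dihydro-2H-pyran-5-yl](methoxy)methylidene}chromium | COc1cc(OCc2ccccc2)cc(OC)c1[C@@H]1C[C@@H](c2ccccc2)OC=C1C(OC)=[Cr](=C=O)(=C=O)(=C=O)(=C=O)=C=O | intermediate
19 | 2-ethynyl-4,4,5,5-tetramethyl-1,3,2-dioxaborolane | C#CB1OC(C)(C)C(C)(C)O1 | starting material
20 | tricarbonylchromium complex of phenol 21 (chromium on the new benzene ring) | COc1cc(OCc2ccccc2)cc(OC)c1[C@@H]1C[C@@H](c2ccccc2)Oc2c(O)c(B3OC(C)(C)C(C)(C)O3)cc(OC)c21.O=C=[Cr](=C=O)=C=O | intermediate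
21 | (2S,4S)-4-[4-(benzyloxy)-2,6-dimethoxyphenyl]-5-methoxy-2-phenyl-7-(4,4,5,5-tetramethyl-1,3,2-dioxaborolan-2-yl)chroman-8-ol | COc1cc(OCc2ccccc2)cc(OC)c1[C@@H]1C[C@@H](c2ccccc2)Oc2c(O)c(B3OC(C)(C)C(C)(C)O3)cc(OC)c21 | intermediate
22 | 2-[(2S,4S)-4-[4-(benzyloxy)-2,6-dimethoxyphenyl]-5,8-dimethoxy-2-phenylchroman-7-yl]-4,4,5,5-tetramethyl-1,3,2-dioxaborolane | COc1cc(OCc2ccccc2)cc(OC)c1[C@@H]1C[C@@H](c2ccccc2)Oc2c(OC)c(B3OC(C)(C)C(C)(C)O3)cc(OC)c21 | intermediate
23 | (2S,4S)-4-[4-(benzyloxy)-2,6-dimethoxyphenyl]-5,8-dimethoxy-2-phenylchroman-7-ol | COc1cc(OCc2ccccc2)cc(OC)c1[C@@H]1C[C@@H](c2ccccc2)Oc2c(OC)c(O)cc(OC)c21 | intermediate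
24 | {[(2S,4S)-4-[4-(benzyloxy)-2,6-dimethoxyphenyl]-5,8-dimethoxy-2-phenylchroman-7-yl]oxy}tri(propan-2-yl)silane | COc1cc(OCc2ccccc2)cc(OC)c1[C@@H]1C[C@@H](c2ccccc2)Oc2c(OC)c(O[Si](C(C)C)(C(C)C)C(C)C)cc(OC)c21 | intermediate
25 | 4-[(2S,4S)-5,8-dimethoxy-2-phenyl-7-(triisopropylsilyloxy)chroman-4-yl]-3,5-dimethoxyphenol | COc1cc(O)cc(OC)c1[C@@H]1C[C@@H](c2ccccc2)Oc2c(OC)c(O[Si](C(C)C)(C(C)C)C(C)C)cc(OC)c21 | intermediate
26 | 2-(hydroxymethyl)-3,5-dimethoxy-4-[(2S,4S)-5,8-dimethoxy-2-phenyl-7-(triisopropylsilyloxy)chroman-4-yl]phenol | COc1cc(O)c(CO)c(OC)c1[C@@H]1C[C@@H](c2ccccc2)Oc2c(OC)c(O[Si](C(C)C)(C(C)C)C(C)C)cc(OC)c21 | intermediate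
27 | 6-hydroxy-2,4-dimethoxy-3-[(2S,4S)-5,8-dimethoxy-2-phenyl-7-(triisopropylsilyloxy)chroman-4-yl]benzaldehyde | COc1cc(O)c(C=O)c(OC)c1[C@@H]1C[C@@H](c2ccccc2)Oc2c(OC)c(O[Si](C(C)C)(C(C)C)C(C)C)cc(OC)c21 | intermediate
28 | 2-(1-hydroxyethyl)-3,5-dimethoxy-4-[(2S,4S)-5,8-dimethoxy-2-phenyl-7-(triisopropylsilyloxy)chroman-4-yl]phenol (carbinol epimers) | COc1cc(O)c(C(C)O)c(OC)c1[C@@H]1C[C@@H](c2ccccc2)Oc2c(OC)c(O[Si](C(C)C)(C(C)C)C(C)C)cc(OC)c21 | intermediate
29 | 1-[6-hydroxy-2,4-dimethoxy-3-[(2S,4S)-5,8-dimethoxy-2-phenyl-7-(triisopropylsilyloxy)chroman-4-yl]phenyl]ethan-1-one | COc1cc(O)c(C(C)=O)c(OC)c1[C@@H]1C[C@@H](c2ccccc2)Oc2c(OC)c(O[Si](C(C)C)(C(C)C)C(C)C)cc(OC)c21 | intermediate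
30 | (E)-3-(dimethylamino)-1-[6-hydroxy-2,4-dimethoxy-3-[(2S,4S)-5,8-dimethoxy-2-phenyl-7-(triisopropylsilyloxy)chroman-4-yl]phenyl]prop-2-en-1-one | COc1cc(O)c(C(=O)/C=C/N(C)C)c(OC)c1[C@@H]1C[C@@H](c2ccccc2)Oc2c(OC)c(O[Si](C(C)C)(C(C)C)C(C)C)cc(OC)c21 | intermediate
31 | 6-[(2S,4S)-5,8-dimethoxy-2-phenyl-7-(triisopropylsilyloxy)chroman-4-yl]-5,7-dimethoxy-4H-chromen-4-one | COc1cc2c(c(OC)c1[C@@H]1C[C@@H](c3ccccc3)Oc3c(OC)c(O[Si](C(C)C)(C(C)C)C(C)C)cc(OC)c31)C(=O)C=CO2 | intermediate
32 | phenylboronic acid | OB(O)c1ccccc1 | starting material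
33 | (2R)-6-[(2S,4S)-5,8-dimethoxy-2-phenyl-7-(triisopropylsilyloxy)chroman-4-yl]-5,7-dimethoxy-2-phenylchroman-4-one | COc1cc2c(c(OC)c1[C@@H]1C[C@@H](c3ccccc3)Oc3c(OC)c(O[Si](C(C)C)(C(C)C)C(C)C)cc(OC)c31)C(=O)C[C@H](c1ccccc1)O2 | intermediate
34 | (2R)-6-[(2S,4S)-5,8-dimethoxy-2-phenyl-7-(triisopropylsilyloxy)chroman-4-yl]-5-hydroxy-7-methoxy-2-phenylchroman-4-one | COc1cc2c(c(O)c1[C@@H]1C[C@@H](c3ccccc3)Oc3c(OC)c(O[Si](C(C)C)(C(C)C)C(C)C)cc(OC)c31)C(=O)C[C@H](c1ccccc1)O2 | intermediate
35 | (2R)-5-hydroxy-6-[(2S,4S)-7-hydroxy-5,8-dimethoxy-2-phenylchroman-4-yl]-7-methoxy-2-phenylchroman-4-one | COc1cc2c(c(O)c1[C@@H]1C[C@@H](c3ccccc3)Oc3c(OC)c(O)cc(OC)c31)C(=O)C[C@H](c1ccccc1)O2 | target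

**Step count and risks**
Total step count: 21. Longest linear sequence: 21 steps (1 to 35; fully linear).

The three steps most likely to fail:

1. Step 10 (key step). What may go wrong: the alkyne inserts in the reverse orientation so that boron ends at C6''; the vinylcarbene intermediate leaks to cyclobutenone or furan products; or the donor-stabilised carbene loses CO too slowly and decomposes. Fallback: carbene 18 is annulated instead with trimethylsilylacetylene (THF, 55 °C), an alkyne whose silicon is known to end next to the new hydroxyl, to give the 7-(trimethylsilyl)chroman-8-ol F1. Fluoride (Bu4NF, wet THF) removes silicon to give the chroman-8-ol F2. Magnesium-mediated ortho-formylation (MgCl2, Et3N, paraformaldehyde), which can only reach C7'', gives the 8-hydroxychroman-7-carbaldehyde F3, and methylation (MeI, K2CO3) gives the 8-methoxychroman-7-carbaldehyde F4. Baeyer–Villiger oxidation (mCPBA, CH2Cl2) gives the aryl formate F5, and methanolysis (K2CO3, MeOH) returns to the route at phenol 23. The C7'' oxygen then comes from a phenol-directed formylation and an aryl migration instead of from boron.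

2. Step 9. What may go wrong: the 5-lithio enol ether 16 undergoes anti β-elimination of the ring alkoxide (ring opening to an alkynyl alkoxide) before Cr(CO)6 traps it, or adds sluggishly next to the bulky aryl group. Fallback without an organolithium: bromide 14 is methoxycarbonylated (Pd(OAc)2, 1,3-bis(diphenylphosphino)propane, CO, MeOH, Et3N, DMF, 70 °C) to the methyl dihydropyran-5-carboxylate F6, saponified (LiOH) to the carboxylic acid F7 and converted with oxalyl chloride into the acid chloride F8. Acylation of K2Cr(CO)5 (from 15 and KC8, THF, −78 °C) gives the potassium acyl chromate F9, which Me3OBF4 methylates to carbene 18.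

3. Step 3. What may go wrong: the β-carbon of chalcone 4 is deactivated by three alkoxy groups and shielded by two ortho substituents, so the addition may stall or lose facial selectivity. Fallback by diastereomer separation: NaOMe-catalysed addition of 5 to 4 gives the racemic keto diester F10, and Krapcho reaction gives the racemic keto ester F11. Transfer hydrogenation with the (S,S) catalyst of step 5 sets (5S) in both enantiomers, giving 8 and the (3S,5S)-hydroxy ester F12. Lactonisation gives trans-lactone 9 and the cis-lactone F13, which are diastereomers and are separated by chromatography; the route continues from 9.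

**Further compounds**
F1 | step 10 | (2S,4S)-4-[4-(benzyloxy)-2,6-dimethoxyphenyl]-5-methoxy-2-phenyl-7-(trimethylsilyl)chroman-8-ol | COc1cc(OCc2ccccc2)cc(OC)c1[C@@H]1C[C@@H](c2ccccc2)Oc2c(O)c([Si](C)(C)C)cc(OC)c21
F2 | step 10 | (2S,4S)-4-[4-(benzyloxy)-2,6-dimethoxyphenyl]-5-methoxy-2-phenylchroman-8-ol | COc1cc(OCc2ccccc2)cc(OC)c1[C@@H]1C[C@@H](c2ccccc2)Oc2c(O)ccc(OC)c21
F3 | step 10 | (2S,4S)-4-[4-(benzyloxy)-2,6-dimethoxyphenyl]-8-hydroxy-5-methoxy-2-phenylchroman-7-carbaldehyde | COc1cc(OCc2ccccc2)cc(OC)c1[C@@H]1C[C@@H](c2ccccc2)Oc2c(O)c(C=O)cc(OC)c21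
F4 | step 10 | (2S,4S)-4-[4-(benzyloxy)-2,6-dimethoxyphenyl]-5,8-dimethoxy-2-phenylchroman-7-carbaldehyde | COc1cc(OCc2ccccc2)cc(OC)c1[C@@H]1C[C@@H](c2ccccc2)Oc2c(OC)c(C=O)cc(OC)c21
F5 | step 10 | (2S,4S)-4-[4-(benzyloxy)-2,6-dimethoxyphenyl]-5,8-dimethoxy-2-phenylchroman-7-yl formate | COc1cc(OCc2ccccc2)cc(OC)c1[C@@H]1C[C@@H](c2ccccc2)Oc2c(OC)c(OC=O)cc(OC)c21
F6 | step 9 | methyl (2S,4S)-4-[4-(benzyloxy)-2,6-dimethoxyphenyl]-2-phenyl-3,4-dihydro-2H-pyran-5-carboxylate | COc1cc(OCc2ccccc2)cc(OC)c1[C@@H]1C[C@@H](c2ccccc2)OC=C1C(=O)OC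
F7 | step 9 | (2S,4S)-4-[4-(benzyloxy)-2,6-dimethoxyphenyl]-2-phenyl-3,4-dihydro-2H-pyran-5-carboxylic acid | COc1cc(OCc2ccccc2)cc(OC)c1[C@@H]1C[C@@H](c2ccccc2)OC=C1C(=O)O
F8 | step 9 | (2S,4S)-4-[4-(benzyloxy)-2,6-dimethoxyphenyl]-2-phenyl-3,4-dihydro-2H-pyran-5-carbonyl chloride | COc1cc(OCc2ccccc2)cc(OC)c1[C@@H]1C[C@@H](c2ccccc2)OC=C1C(=O)Cl
F9 | step 9 | potassium pentacarbonyl[(2S,4S)-4-[4-(benzyloxy)-2,6-dimethoxyphenyl]-2-phenyl-3,4-dihydro-2H-pyran-5-carbonyl]chromate | COc1cc(OCc2ccccc2)cc(OC)c1[C@@H]1C[C@@H](c2ccccc2)OC=C1C([O-])=[Cr](=C=O)(=C=O)(=C=O)(=C=O)=C=O.[K+]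
F10 | step 3 | racemic dimethyl 2-[1-[4-(benzyloxy)-2,6-dimethoxyphenyl]-3-oxo-3-phenylpropyl]propanedioate | COc1cc(OCc2ccccc2)cc(OC)c1C(CC(=O)c1ccccc1)C(C(=O)OC)C(=O)OC
F11 | step 3 | racemic methyl 3-[4-(benzyloxy)-2,6-dimethoxyphenyl]-5-oxo-5-phenylpentanoate | COc1cc(OCc2ccccc2)cc(OC)c1C(CC(=O)c1ccccc1)CC(=O)OC
F12 | step 3 | methyl (3S,5S)-3-[4-(benzyloxy)-2,6-dimethoxyphenyl]-5-hydroxy-5-phenylpentanoate | COc1cc(OCc2ccccc2)cc(OC)c1[C@@H](C[C@H](O)c1ccccc1)CC(=O)OC
F13 | step 3 | (4S,6S)-4-[4-(benzyloxy)-2,6-dimethoxyphenyl]-6-phenyloxan-2-one (cis) | COc1cc(OCc2ccccc2)cc(OC)c1[C@H]1C[C@@H](c2ccccc2)OC(=O)C1
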